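**Plan**

- Retrosynthetic cuts: (a) the bond between the stereogenic ring CH of the 2,2-dimethyl-6-methylidenecyclohexyl unit and the chain CH2; (b) the bond between the CH2OH-bearing alkene carbon and that two-carbon link (as a vinyl group); (c) the C–CH2OH bond; (d) C13–C14 of sclareol.
- Forward: (−)-sclareol supplies the decalin and the chain up to the alkene; its C16 methyl becomes the alkene carbon that carries CH2OH. The sequence is methyl ketone, 2-alkyn-1-ol, anti-vinylmagnesiation, hydroboration, bromide; the monocycle is attached last.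
- Key step: a Cu/phosphoramidite-catalysed SN2′ coupling of the chain Grignard reagent with achiral 1-(chloromethyl)-3,3-dimethylcyclohex-1-ene makes the last C–C bond, the ring stereocentre and the exocyclic methylene in one operation.
- Enabling feature: in the monocycle the stereogenic CH lies between the CMe2 carbon and the carbon bearing the exocyclic =CH2. It is therefore the γ-terminus of an allyl unit whose α-terminus is that CH2, so the ring partner needs neither a stereocentre nor a preformed exocyclic alkene.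
- Stereochemistry: C5, C8, C9 and C10 come unchanged from sclareol; the alkene geometry comes from the five-membered magnesium chelate of the carbomagnesiation; the (S) ring centre comes from the catalyst alone.

Key step: step 11

Assumption: the sense of induction of the phosphoramidite–copper catalyst on 20 is taken to follow that on unsubstituted 1-(chloromethyl)cyclohexene, and the ligand antipode that directs the alkyl group to the Si face of C2 of 20 is used.

Abbreviations in names: DecOH = (1R,2R,4aS,8aS)-2-hydroxy-2,5,5,8a-tetramethyldecahydronaphthalen-1-yl; DecOTES = the same group with the 2-OH as its triethylsilyl ether. Labdane numbering is used for the sclareol-derived carbons; C1, C2 and C3 of 20 are the CH2Cl-bearing ring carbon, the ring CH= and the CMe2 carbon.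

**Step 1**
Reactants: 1 (−)-sclareol
Product: 3 4-(DecOH)butan-2-one (8α-hydroxy-14,15-dinorlabdan-13-one), via tetraol 2 (not isolated)
Conditions: OsO4 (2 mol %), NaIO4 (4 equiv), THF/H2O, 45 °C
Reagents that add atoms: none
Why: Catalytic dihydroxylation of the vinyl group and double periodate cleavage of the resulting 13,14,15-triol unit (Lemieux–Johnson oxidation) should excise C14 and C15 and leave the C13 methyl ketone, with the four ring stereocentres untouched.

**Step 2**
Reactants: 3 4-(DecOH)butan-2-one
Product: 4 4-(DecOTES)butan-2-one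
Conditions: TESOTf, 2,6-lutidine, CH2Cl2, −78 to 0 °C; aqueous citric acid work-up
Reagents that add atoms: triethylsilyl trifluoromethanesulfonate, CC[Si](CC)(CC)OS(=O)(=O)C(F)(F)F
Why: O-Silylation of the hindered tertiary 8-OH with a silyl triflate and a hindered base masks the only acidic group before the enolate, Grignard and borane steps; any silyl enol ether is returned to the ketone by the mildly acidic work-up.

**Step 3**
Reactants: 4 4-(DecOTES)butan-2-one
Product: 8 5-(DecOTES)pent-2-yn-1-ol, via lithium enolate 5 (not isolated), via enol phosphate 6 (not isolated), via lithium acetylide 7 (not isolated)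
Conditions: LDA (1.1 equiv), THF, −78 °C; ClP(O)(OEt)2, −78 °C to rt; LDA (2.4 equiv), −78 °C to rt; (CH2O)n (excess), 0 °C to rt; aqueous NH4Cl
Reagents that add atoms: paraformaldehyde (as formaldehyde), C=O
Why: Kinetic deprotonation at the methyl group, O-phosphorylation and base-induced elimination of the enol phosphate convert the methyl ketone into the terminal acetylide (ketone-to-alkyne conversion through an enol phosphate), which adds to formaldehyde to give the 2-alkyn-1-ol.

**Step 4**
Reactants: 8 5-(DecOTES)pent-2-yn-1-ol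
Product: 10 (2E)-2-ethenyl-5-(DecOTES)pent-2-en-1-ol, via oxamagnesacycle 9 (not isolated)
Conditions: CH2=CHMgCl (4 equiv), THF/toluene, 80 °C; aqueous NH4Cl, 0 °C
Reagents that add atoms: vinylmagnesium chloride, C=C[Mg]Cl
Why: In this alkoxide-directed anti-carbomagnesiation of a 2-alkyn-1-ol the magnesium alkoxide delivers the vinyl group to the proximal alkyne carbon while magnesium ends on the distal carbon in a five-membered chelate, so protonolysis places H cis to CH2OH and the vinyl group cis to the decalin-bearing chain, which is the alkene geometry of the target.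

**Step 5**
Reactants: 10 (2E)-2-ethenyl-5-(DecOTES)pent-2-en-1-ol
Product: 11 tert-butyl{[(2E)-2-ethenyl-5-(DecOTES)pent-2-en-1-yl]oxy}dimethylsilane
Conditions: TBSCl, imidazole, DMF, 0 °C to rt
Reagents that add atoms: tert-butyldimethylsilyl chloride, CC(C)(C)[Si](C)(C)Cl
Why: Standard O-silylation of the primary allylic alcohol, so that no O–H is present during hydroboration and Grignard formation.

**Step 6**
Reactants: 11 tert-butyl{[(2E)-2-ethenyl-5-(DecOTES)pent-2-en-1-yl]oxy}dimethylsilane
Product: 13 (3E)-3-{[(tert-butyldimethylsilyl)oxy]methyl}-6-(DecOTES)hex-3-en-1-ol, via alkylborane 12 (not isolated)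
Conditions: 9-BBN, THF, 0 °C to rt; then NaOH, H2O2, 0 °C to rt
Reagents that add atoms: hydrogen peroxide, OO
Why: Anti-Markovnikov hydroboration of the monosubstituted vinyl terminus of the 2-substituted 1,3-diene by the bulky dialkylborane should leave the trisubstituted alkene untouched, and oxidation of the C–B bond gives the primary alcohol.

**Step 7**
Reactants: 13 (3E)-3-{[(tert-butyldimethylsilyl)oxy]methyl}-6-(DecOTES)hex-3-en-1-ol
Product: 14 {[(2E)-2-(2-bromoethyl)-5-(DecOTES)pent-2-en-1-yl]oxy}(tert-butyl)dimethylsilane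
Conditions: CBr4, PPh3, 2,6-lutidine (cat.), CH2Cl2, 0 °C
Reagents that add atoms: carbon tetrabromide, BrC(Br)(Br)Br
Why: Appel reaction of the primary alcohol under buffered conditions that both silyl ethers should tolerate.

**Step 8**
Reactants: 15 3-methylcyclohex-2-en-1-one
Product: 17 3,3-dimethylcyclohex-1-en-1-yl trifluoromethanesulfonate, via lithium enolate 16 (not isolated)
Conditions: Me2CuLi (from MeLi and CuI), Et2O, 0 °C; then PhNTf2, THF, 0 °C to rt
Reagents that add atoms: lithium dimethylcuprate, [Li+].C[Cu-]C; N-phenylbis(trifluoromethanesulfonimide), O=S(=O)(N(c1ccccc1)S(=O)(=O)C(F)(F)F)C(F)(F)F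
Why: Conjugate addition of the cuprate creates the gem-dimethyl carbon and a regiodefined enolate, and O-triflation fixes the double bond between C1 and C2, next to the quaternary carbon.

**Step 9**
Reactants: 17 3,3-dimethylcyclohex-1-en-1-yl trifluoromethanesulfonate
Product: 18 (3,3-dimethylcyclohex-1-en-1-yl)methanol
Conditions: Bu3SnCH2OH, Pd(PPh3)4 (5 mol %), LiCl (3 equiv), 1,4-dioxane, 100 °C
Reagents that add atoms: (tributylstannyl)methanol, CCCC[Sn](CCCC)(CCCC)CO
Why: Stille coupling of the vinyl triflate with the hydroxymethylstannane transfers CH2OH to C1 with the double bond held in place.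

**Step 10**
Reactants: 18 (3,3-dimethylcyclohex-1-en-1-yl)methanol
Product: 20 1-(chloromethyl)-3,3-dimethylcyclohex-1-ene, via allylic mesylate 19 (not isolated)
Conditions: MsCl, Et3N, CH2Cl2, −20 °C; then LiCl, THF, 0 °C to rt
Reagents that add atoms: lithium chloride, [Li+].[Cl-]
Why: Mesylation and SN2 displacement by chloride at the primary allylic carbon; attack at the hindered ring carbon next to CMe2 (allylic transposition) is not expected.

**Step 11**
Reactants: 14 {[(2E)-2-(2-bromoethyl)-5-(DecOTES)pent-2-en-1-yl]oxy}(tert-butyl)dimethylsilane; 20 1-(chloromethyl)-3,3-dimethylcyclohex-1-ene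
Product: 22 tert-butyl{[(2E)-2-{2-[(1S)-2,2-dimethyl-6-methylidenecyclohexyl]ethyl}-5-(DecOTES)pent-2-en-1-yl]oxy}dimethylsilane, via Grignard reagent 21 (not isolated)
Conditions: Mg, Et2O, reflux (14 to 21); then slow addition over 2 h to 20 (1.5 equiv), copper(I) thiophene-2-carboxylate (5 mol %), BINOL-derived bis(1-arylethyl)amine phosphoramidite (6 mol %, antipode as assumed), CH2Cl2, −78 °C
Reagents that add atoms: none
Why: The alkyl Grignard reagent 21 transmetalates to a chiral phosphoramidite–copper(I) species that binds the C1=C2 π-bond of 20 anti to the C–Cl bond and adds oxidatively with loss of chloride to a γ-σ-allylcopper(III) intermediate at C2, which should eliminate reductively to the C2–alkyl bond faster than it isomerises to the primary α-copper species, so the double bond is left exocyclic (Cu-catalysed asymmetric allylic alkylation, SN2′ mode). The closest known reaction type is the copper/phosphoramidite-catalysed addition of primary alkyl Grignard reagents to 1-(chloromethyl)cycloalkenes, which gives 2-alkyl-1-methylidenecycloalkanes. No ring is closed. The only new stereocentre, the ring CH between CMe2 and C(=CH2), is set by the ligand, which selects the Si face of C2 (priorities C1 > C3 > H) and so gives the (S) configuration; the decalin stereocentres are seven bonds away, so the catalyst antipode alone decides the diastereomer. The step needs γ- over α-selectivity and high facial selectivity: the first is served by the chloride leaving group, the non-coordinating solvent and slow addition of the Grignard reagent at −78 °C, the second by the rigid cyclic allyl chloride, whose alkene geometry is fixed. The silyl ethers and the trisubstituted alkene of 21 are inert, and no acid is present that could move the exocyclic double bond into the ring.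

**Step 12**
Reactants: 22 tert-butyl{[(2E)-2-{2-[(1S)-2,2-dimethyl-6-methylidenecyclohexyl]ethyl}-5-(DecOTES)pent-2-en-1-yl]oxy}dimethylsilane
Product: 23 (2E)-2-{2-[(1S)-2,2-dimethyl-6-methylidenecyclohexyl]ethyl}-5-(DecOH)pent-2-en-1-ol (CNP0209309.1)
Conditions: TBAF, THF, rt to 45 °C
Reagents that add atoms: none
Why: Fluoride cleaves the primary TBS ether and, on gentle warming, the hindered tertiary TES ether without acid, so the exocyclic alkene and the tertiary alcohol are not at risk.

**Compound list**

1 | (−)-sclareol, (13R)-labd-14-ene-8α,13-diol | C=C[C@](C)(O)CC[C@@H]1[C@@]2(C)CCCC(C)(C)[C@@H]2CC[C@@]1(C)O | starting material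
2 | (13R)-labdane-8α,13,14,15-tetraol (mixture at C14) | OCC(O)[C@](C)(O)CC[C@@H]1[C@@]2(C)CCCC(C)(C)[C@@H]2CC[C@@]1(C)O | intermediate
3 | 4-(DecOH)butan-2-one (8α-hydroxy-14,15-dinorlabdan-13-one) | CC(=O)CC[C@@H]1[C@@]2(C)CCCC(C)(C)[C@@H]2CC[C@@]1(C)O | intermediate
4 | 4-(DecOTES)butan-2-one | CC(=O)CC[C@@H]1[C@@]2(C)CCCC(C)(C)[C@@H]2CC[C@@]1(C)O[Si](CC)(CC)CC | intermediate
5 | lithium 4-(DecOTES)but-1-en-2-olate | [Li]OC(=C)CC[C@@H]1[C@@]2(C)CCCC(C)(C)[C@@H]2CC[C@@]1(C)O[Si](CC)(CC)CC | intermediate
6 | diethyl 4-(DecOTES)but-1-en-2-yl phosphate | C=C(OP(=O)(OCC)OCC)CC[C@@H]1[C@@]2(C)CCCC(C)(C)[C@@H]2CC[C@@]1(C)O[Si](CC)(CC)CC | intermediate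
7 | [4-(DecOTES)but-1-yn-1-yl]lithium | [Li]C#CCC[C@@H]1[C@@]2(C)CCCC(C)(C)[C@@H]2CC[C@@]1(C)O[Si](CC)(CC)CC | intermediate
8 | 5-(DecOTES)pent-2-yn-1-ol | OCC#CCC[C@@H]1[C@@]2(C)CCCC(C)(C)[C@@H]2CC[C@@]1(C)O[Si](CC)(CC)CC | intermediate
9 | 4-ethenyl-3-[2-(DecOTES)ethyl]-2,5-dihydro-1,2-oxamagnesole (five-membered C–Mg–O chelate) | C=CC1=C(CC[C@@H]2[C@@]3(C)CCCC(C)(C)[C@@H]3CC[C@@]2(C)O[Si](CC)(CC)CC)[Mg]OC1 | intermediate
10 | (2E)-2-ethenyl-5-(DecOTES)pent-2-en-1-ol | C=C/C(=C\CC[C@@H]1[C@@]2(C)CCCC(C)(C)[C@@H]2CC[C@@]1(C)O[Si](CC)(CC)CC)CO | intermediate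
11 | tert-butyl{[(2E)-2-ethenyl-5-(DecOTES)pent-2-en-1-yl]oxy}dimethylsilane | C=C/C(=C\CC[C@@H]1[C@@]2(C)CCCC(C)(C)[C@@H]2CC[C@@]1(C)O[Si](CC)(CC)CC)CO[Si](C)(C)C(C)(C)C | intermediate
12 | 9-[(3E)-3-{[(tert-butyldimethylsilyl)oxy]methyl}-6-(DecOTES)hex-3-en-1-yl]-9-borabicyclo[3.3.1]nonane | C1CCC2CCCC1B2CC/C(=C\CC[C@@H]3[C@@]4(C)CCCC(C)(C)[C@@H]4CC[C@@]3(C)O[Si](CC)(CC)CC)CO[Si](C)(C)C(C)(C)C | intermediate
13 | (3E)-3-{[(tert-butyldimethylsilyl)oxy]methyl}-6-(DecOTES)hex-3-en-1-ol | OCC/C(=C\CC[C@@H]1[C@@]2(C)CCCC(C)(C)[C@@H]2CC[C@@]1(C)O[Si](CC)(CC)CC)CO[Si](C)(C)C(C)(C)C | intermediate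
14 | {[(2E)-2-(2-bromoethyl)-5-(DecOTES)pent-2-en-1-yl]oxy}(tert-butyl)dimethylsilane | BrCC/C(=C\CC[C@@H]1[C@@]2(C)CCCC(C)(C)[C@@H]2CC[C@@]1(C)O[Si](CC)(CC)CC)CO[Si](C)(C)C(C)(C)C | intermediate
15 | 3-methylcyclohex-2-en-1-one | CC1=CC(=O)CCC1 | starting material
16 | lithium 3,3-dimethylcyclohex-1-en-1-olate | [Li]OC1=CC(C)(C)CCC1 | intermediate
17 | 3,3-dimethylcyclohex-1-en-1-yl trifluoromethanesulfonate | CC1(C)CCCC(OS(=O)(=O)C(F)(F)F)=C1 | intermediate
18 | (3,3-dimethylcyclohex-1-en-1-yl)methanol | CC1(C)CCCC(CO)=C1 | intermediate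
19 | (3,3-dimethylcyclohex-1-en-1-yl)methyl methanesulfonate | CC1(C)CCCC(COS(C)(=O)=O)=C1 | intermediate
20 | 1-(chloromethyl)-3,3-dimethylcyclohex-1-ene | CC1(C)CCCC(CCl)=C1 | intermediate
21 | [(3E)-3-{[(tert-butyldimethylsilyl)oxy]methyl}-6-(DecOTES)hex-3-en-1-yl]magnesium bromide | Br[Mg]CC/C(=C\CC[C@@H]1[C@@]2(C)CCCC(C)(C)[C@@H]2CC[C@@]1(C)O[Si](CC)(CC)CC)CO[Si](C)(C)C(C)(C)C | intermediate
22 | tert-butyl{[(2E)-2-{2-[(1S)-2,2-dimethyl-6-methylidenecyclohexyl]ethyl}-5-(DecOTES)pent-2-en-1-yl]oxy}dimethylsilane | C=C1CCCC(C)(C)[C@@H]1CC/C(=C\CC[C@@H]1[C@@]2(C)CCCC(C)(C)[C@@H]2CC[C@@]1(C)O[Si](CC)(CC)CC)CO[Si](C)(C)C(C)(C)C | intermediate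
23 | (2E)-2-{2-[(1S)-2,2-dimethyl-6-methylidenecyclohexyl]ethyl}-5-[(1R,2R,4aS,8aS)-2-hydroxy-2,5,5,8a-tetramethyldecahydronaphthalen-1-yl]pent-2-en-1-ol | C=C1CCCC(C)(C)[C@@H]1CC/C(=C\CC[C@@H]1[C@@]2(C)CCCC(C)(C)[C@@H]2CC[C@@]1(C)O)CO | target

**Step count**

Total: 12 steps. Longest linear sequence: 9 steps (steps 1–7, 11, 12); the ring fragment takes 3 steps (8–10).

**Steps most likely to fail**

Step 11. The copper reagent may substitute directly at the exocyclic CH2 (SN2 instead of SN2′) because the γ-carbon is shielded by the neighbouring gem-dimethyl carbon, the catalyst may discriminate the two faces of C2 poorly, and Grignard formation may be eroded by Wurtz coupling. In the fallback the stereocentre is made on the small ring fragment and the halves are joined at the other end of the two-carbon link. It sets out from 18 and 8 and comes back to the route at 23. Johnson–Claisen rearrangement of 18 (MeC(OEt)3, EtCO2H cat., 140 °C) should give racemic ethyl (2,2-dimethyl-6-methylidenecyclohexyl)acetate F1, with the new bond on the ring carbon next to CMe2 and the alkene exocyclic. Saponification (LiOH, THF/H2O) gives (2,2-dimethyl-6-methylidenecyclohexyl)acetic acid F2, which is resolved by crystallisation as 1-phenylethylammonium [(1S)-2,2-dimethyl-6-methylidenecyclohexyl]acetate F3, using the amine of whichever enantiomeric series gives the less soluble salt with the (1S) acid. LiAlH4 reduces the salt to 2-[(1S)-2,2-dimethyl-6-methylidenecyclohexyl]ethan-1-ol F4, the Appel reaction gives (2S)-2-(2-bromoethyl)-1,1-dimethyl-3-methylidenecyclohexane F5, and magnesium gives {2-[(1S)-2,2-dimethyl-6-methylidenecyclohexyl]ethyl}magnesium bromide F6. Copper(I) iodide-catalysed, alkoxide-directed anti-carbomagnesiation of 8 (deprotonated beforehand with EtMgBr) with F6 forms the C–C bond at the proximal alkyne carbon with the same geometry as in step 4 and should give (2E)-2-{2-[(1S)-2,2-dimethyl-6-methylidenecyclohexyl]ethyl}-5-(DecOTES)pent-2-en-1-ol F7; TBAF then gives 23.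

Step 4. Addition of the vinyl group across the dialkyl-substituted alkynol may be slow, with competing syn-addition or decomposition at the temperature needed. The fallback replaces carbometalation by hydrometalation and cross-coupling; it sets out from 8 and comes back at 10. Hydroxyl-directed, ruthenium-catalysed trans-hydrostannation ([Cp*RuCl]4 cat., Bu3SnH, CH2Cl2) should place tin on the proximal carbon and hydrogen trans to it, giving (2Z)-2-(tributylstannyl)-5-(DecOTES)pent-2-en-1-ol F8. Stille coupling with vinyl bromide (Pd(PPh3)4, copper(I) thiophene-2-carboxylate, DMF) with retention then gives 10.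

Step 9. Transfer of the hydroxymethyl group from tin may be slow, with competing butyl transfer and reduction of the triflate. The fallback introduces the carbon by carbonylation and sets the oxidation level afterwards; it sets out from 17 and comes back at 18. Palladium-catalysed methoxycarbonylation (Pd(OAc)2, PPh3, CO 1 atm, MeOH, Et3N, DMF, 60 °C) should give methyl 3,3-dimethylcyclohex-1-ene-1-carboxylate F9, and DIBAL (CH2Cl2, −78 °C) reduces it to 18.

**Further compounds**

F1 | step 11 | ethyl (2,2-dimethyl-6-methylidenecyclohexyl)acetate (racemic) | CCOC(=O)CC1C(=C)CCCC1(C)C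
F2 | step 11 | (2,2-dimethyl-6-methylidenecyclohexyl)acetic acid (racemic) | OC(=O)CC1C(=C)CCCC1(C)C
F3 | step 11 | 1-phenylethylammonium [(1S)-2,2-dimethyl-6-methylidenecyclohexyl]acetate (one enantiomer of the amine, whose configuration the SMILES omits) | C=C1CCCC(C)(C)[C@@H]1CC(=O)[O-].CC([NH3+])c1ccccc1
F4 | step 11 | 2-[(1S)-2,2-dimethyl-6-methylidenecyclohexyl]ethan-1-ol | C=C1CCCC(C)(C)[C@@H]1CCO
F5 | step 11 | (2S)-2-(2-bromoethyl)-1,1-dimethyl-3-methylidenecyclohexane | C=C1CCCC(C)(C)[C@@H]1CCBr
F6 | step 11 | {2-[(1S)-2,2-dimethyl-6-methylidenecyclohexyl]ethyl}magnesium bromide | C=C1CCCC(C)(C)[C@@H]1CC[Mg]Br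
F7 | step 11 | (2E)-2-{2-[(1S)-2,2-dimethyl-6-methylidenecyclohexyl]ethyl}-5-(DecOTES)pent-2-en-1-ol | C=C1CCCC(C)(C)[C@@H]1CC/C(=C\CC[C@@H]1[C@@]2(C)CCCC(C)(C)[C@@H]2CC[C@@]1(C)O[Si](CC)(CC)CC)CO
F8 | step 4 | (2Z)-2-(tributylstannyl)-5-(DecOTES)pent-2-en-1-ol | CCCC[Sn](CCCC)(CCCC)/C(=C\CC[C@@H]1[C@@]2(C)CCCC(C)(C)[C@@H]2CC[C@@]1(C)O[Si](CC)(CC)CC)CO
F9 | step 9 | methyl 3,3-dimethylcyclohex-1-ene-1-carboxylate | COC(=O)C1=CC(C)(C)CCC1
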